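Readings and results are simulated for an exercise; noise was put on by code.

One mole of partner makes one mole of target, and a second mole of partner destroys that target as over-reaction product. What does that do to the set-ups below?

| flask | starting material | second substrate | partner | free catalyst | remark | time |
|---|---|---|---|---|---|---|
| summer | 0.30 M | 0.15 M | 0.315 M | 39 mM | run made earlier |  |
| winter | 0.30 M | 0.15 M | 0.63 M | 39 mM | run made earlier |  |
| eta | 0.30 M | 0.150 M | 0.315 M | 39 mM | one stirred flow tank at steady state, fed with the mixture as stated, mean residence time 2.5 min |  |
| theta | 0.30 M (fed, over 2.00 min) | 0.150 M | 0.315 M | 39 mM | a stirred flask in which starting material is dosed at a steady rate over 2.00 min without added volume, worked up at 2.5 min | 2.5 min |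
| beta | 0.30 M | 0.150 M (fed, over 2.00 min) | 0.315 M | 39 mM | all but second substrate at the start; second substrate goes in evenly over 2.00 min, the run ends at 2.5 min | 2.5 min |
| alpha | 0.30 M | 0.150 M | 0.315 M | 39 mM | a closed flask charged with all of it at once and left for 2.5 min | 2.5 min |

summer run (percent of the starting material charged)

| time / min | target / % | starting material / % |
|---|---|---|
| 0.333 | 31.9 | 58.8 |
| 0.667 | 36.6 | 46.7 |
| 1.00 | 40.2 | 39.0 |
| 1.33 | 40.3 | 34.4 |
| 2.00 | 39.3 | 33.9 |
| 2.50 | 39.0 | 31.3 |

winter run (percent of the starting material charged)

| time / s | target / % | starting material / % |
|---|---|---|
| 10.0 | 36.1 | 56.1 |
| 15.0 | 40.7 | 44.3 |

(readings scatter by 1 percentage point)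

- the set-up with the highest amount of target at the outlet or at the end, in percent of the starting material put in ("none" if the first two lie within 2 percentage points) (eta / theta / beta / alpha / none)
- amount of target at the outlet or at the end, in percent of the starting material put in, eta
- amount of target at the outlet or at the end, in percent of the starting material put in, theta
- amount of target at the outlet or at the end, in percent of the starting material put in, beta
- amount of target at the outlet or at the end, in percent of the starting material put in, alpha

- the stated concentrations are those of everything mixed, before any reaction; amounts are the same in each set-up
- on the list of suspects stand: catalyst intermediate A -> spent catalyst; second substrate + free catalyst <-> catalyst intermediate B; partner + target -> over-reaction product; partner + catalyst intermediate A -> free catalyst + target; partner + catalyst intermediate B -> free catalyst + second product; starting material + free catalyst <-> catalyst intermediate A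
- the feed brings no volume worth counting
- the earlier runs were made in a closed, stirred flask

The forecast takes a budget view, with partner as the reagent to ration. I take a series view: starting material goes to target, and target goes on to over-reaction product. Turnover follows c(partner): the winter run leaves 56.1% starting material at 10.0 s with 0.63 M partner, and the summer run leaves 58.8% at 0.333 min with 0.315 M. The over-reaction step takes one partner too, so c(partner) should cancel from a ratio of the two fractional loss rates.

Count whatever is missing from target plus starting material as over-reaction product, a small correction to the large readings. Dividing target's fractional loss rate by that of starting material, the summer run reads 0.942 between its first two readings. The winter run reads 0.798. Both carry the scatter of their readings. I carry their mean, s = 0.870, as the selectivity factor of target against starting material.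

In a stirred tank, let r be starting material reacted per starting material left at the outlet. Over-reaction product per target is then s times r, so target's share of the feed is r over (one plus r) times (one plus s r). Its peak over r is the reciprocal of the square of one plus the root of s, here 26.8%, and c(partner) does not enter while s holds. In a closed flask with a fraction a of starting material left, target's share is a raised to s, less a, over one minus s. I hold no number for theta or beta.

The forecast names beta as best, with eta 36% (29% to 43%), theta 32% (24% to 40%), beta 48% (40% to 58%) and alpha 39% (37% to 41%). Its ground for eta: “The stirred tank (eta) runs at low partner with slow turnover and lands slightly below batch.” We part on eta, where even its low end stands above my 26.8%.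

The flasks give eta 26.3%, theta 33.3%, beta 49.2% and alpha 40.0%, with beta best.

    catalyst intermediate A → spent catalyst (k = 0.0100 s⁻¹)
    second substrate + free catalyst ⇌ catalyst intermediate B (K = 17.0 M⁻¹, k = 1.80 M⁻¹ s⁻¹)
    partner + target → over-reaction product (k = 0.0780 M⁻¹ s⁻¹)
    partner + catalyst intermediate A → free catalyst + target (k = 3.50 M⁻¹ s⁻¹)
    partner + catalyst intermediate B → free catalyst + second product (k = 0.130 M⁻¹ s⁻¹)
    starting material + free catalyst ⇌ catalyst intermediate A (K = 2.40 M⁻¹, k = 15.0 M⁻¹ s⁻¹)

Eta's outlet holds 22.7% over-reaction product on 26.3% target. Counting the remainder as starting material, that reads s = 0.876, against 0.870 carried. Eta stays low through two steps acting together, the turning of target into over-reaction product and the undoing of catalyst intermediate A into starting material and free catalyst: with the first taken away eta gives 59.2%, with the second taken away 52.7%. In alpha, s and the 30.9% starting material left give 39.2%, and the flask holds 40.0%. The budget view keeps its region in beta, where the slow dosing of second substrate is part of the result: with that dosing taken away, beta gives 40.0% against 49.2%.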